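**Plan**

Numbering used throughout: ring atoms C1 (allylic OAc carbon), C2=C3 (CH3 on C3), C4, C5, C6=C7 (carboxyl carbon C14 on C7), C8, C9 (OAc), C10 (i-Pr).
Enabling feature: C1 carries oxygen and C7 carries the carboxyl carbon, and they are linked through C8–C9–C10 on one side and C2–C6 on the other. A C1–C7 bond therefore divides the ten-membered ring into a cyclopentane (C1, C7, C8, C9, C10) and a cycloheptene (C1 to C7). This cis-fused bicyclo[5.3.0] β-hydroxy ester, with a sulfonate on C6, can break C1–C7 again to return C1=O and the C6=C7 enoate.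
Retrosynthetic cuts: the two acetates and the tert-butyl ester; C1–H (back to the enone); reconnection of C1–C7; then C1–C2 (alkenyllithium to ketone), C6–C7 (aldol), C1–C7 (Dieckmann), C9–C10 (syn aldol) and C3–C4 (carbocupration of propyne).
Forward order: chain C14–C7–C8–C9–C10–C1, five-membered ring, C6–C2 arm on C7, seven-membered ring, fragmentation to the ten-membered ring, then C1 reduction, acetylation and ester cleavage.
Stereochemistry: C9 and C10 from the (S)-benzyloxazolidinone syn aldol; C1 from C9-hydroxyl-directed 1,3-anti reduction; cis C2=C3 from the (Z)-alkenyl iodide held in the cycloheptene; ring-cis C6=C7 from the anti-periplanar fragmentation. The transient centres C1, C6 and C7 need only the correct relative configuration, which the tether (cis fusion) and a C1-hydroxyl-directed reduction of a C6 ketone enforce.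

Key step: step 12

Remark on the chemistry: C6 and C7 are created in step 6 without reliable control, and both are erased in step 12. C6 is therefore carried as an epimer mixture until it is reset in steps 9 and 10. The aldol adduct and the bicyclic intermediates are written for the C7 epimer expected from attack anti to the C10 isopropyl group; the other C7 epimer should take the same steps to the same ten-membered product.

**Route**

Step 1
Reactants: 1 2-(1,3-dioxolan-2-yl)ethylmagnesium bromide (THF solution); 2 propyne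
Product: 4 2-[(3Z)-4-iodo-3-methylbut-3-en-1-yl]-1,3-dioxolane, via alkenylcopper 3 (not isolated)
Conditions: CuBr·SMe2, Et2O/Me2S, −45 °C; 2, −25 °C; I2, THF, −50 → 0 °C
Reagents that add atoms: iodine, [I][I]
Why: Normant carbocupration adds the alkylcopper syn across the terminal alkyne with copper on the terminal carbon, so copper and the new chain are cis, and iodinolysis with retention gives the (Z)-alkenyl iodide that later places C1 and C4 cis on C2=C3.

Step 2
Reactants: 4 2-[(3Z)-4-iodo-3-methylbut-3-en-1-yl]-1,3-dioxolane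
Product: 5 (4Z)-5-iodo-4-methylpent-4-enal
Conditions: HCl (2 M aq), THF, 40 °C
Reagents that add atoms: water, O
Why: Acid-catalysed acetal hydrolysis releases the aldehyde, the alkenyl iodide being inert to dilute aqueous acid.

Step 3
Reactants: 6 (S)-4-benzyl-3-(3-methylbutanoyl)oxazolidin-2-one; 7 tert-butyl 4-oxobutanoate
Product: 9 tert-butyl (4R,5S)-5-[(4S)-4-benzyl-2-oxo-1,3-oxazolidine-3-carbonyl]-4-hydroxy-6-methylheptanoate, via boron enolate 8 (not isolated)
Conditions: Bu2BOTf, i-Pr2NEt, CH2Cl2, 0 °C; 7, −78 → 0 °C; H2O2, pH 7 buffer, MeOH, 0 °C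
Reagents that add atoms: none
Why: Evans boron aldol reaction in which the Z-enolate 8 reacts through a Zimmerman–Traxler chair on the enolate face away from the benzyl group, giving the syn adduct that fixes C9 (R) and C10 (S).

Step 4
Reactants: 9 syn-aldol imide
Product: 10 tert-butyl (4R,5S)-5-[(4S)-4-benzyl-2-oxo-1,3-oxazolidine-3-carbonyl]-4-[(tert-butyldimethylsilyl)oxy]-6-methylheptanoate
Conditions: TBSOTf, 2,6-lutidine, CH2Cl2, −78 °C
Reagents that add atoms: tert-butyldimethylsilyl trifluoromethanesulfonate, CC(C)(C)[Si](C)(C)OS(=O)(=O)C(F)(F)F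
Why: Silyl triflate silylation with a hindered pyridine base caps the hindered C9 hydroxyl at low temperature, where neither retro-aldol nor cleavage of the tert-butyl ester is expected.

Step 5
Reactants: 10 silylated aldol imide
Product: 11 tert-butyl (3S,4R)-4-[(tert-butyldimethylsilyl)oxy]-2-oxo-3-(propan-2-yl)cyclopentane-1-carboxylate (ring atoms C7, C1, C10, C9, C8; C7 epimers and enol)
Conditions: LiN(SiMe3)2 (2.2 equiv), THF, −78 → 0 °C; aq NH4Cl
Reagents that add atoms: none
Why: Dieckmann-type intramolecular Claisen acylation in which the C7 ester enolate attacks the imide carbonyl C1 (5-exo-trig) and expels the oxazolidinone anion; the α-branched imide resists deprotonation at C10 because of 1,3-allylic strain, and the product rests as its stabilised β-keto ester enolate until the quench, which protects C10 and the C9 silyloxy group from elimination.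

Step 6
Reactants: 11 cyclopentanone β-keto ester; 5 (4Z)-5-iodo-4-methylpent-4-enal
Product: 12 C7 aldol adduct of 11 carrying the (4Z)-1-hydroxy-5-iodo-4-methylpent-4-en-1-yl chain on C7 (chain cis to the C9 silyloxy group and trans to the C10 isopropyl group; C6 epimers)
Conditions: MgBr2·OEt2, Et3N, CH2Cl2, −20 → 0 °C; aq NH4Cl
Reagents that add atoms: none
Why: Soft-enolisation aldol addition of the magnesium-chelated β-keto ester enolate to the aldehyde, in which the magnesium-chelated aldolate resists reversal and the fully substituted C7 cannot dehydrate; attack anti to the pseudo-axial C10 isopropyl group is expected and C6 is left uncontrolled on purpose.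

Step 7
Reactants: 12 C7 aldol adduct
Product: 13 C6 trimethylsilyl ether of 12
Conditions: 1-(trimethylsilyl)imidazole, CH2Cl2, 20 °C
Reagents that add atoms: 1-(trimethylsilyl)imidazole, C[Si](C)(C)n1ccnc1
Why: Neutral O-silylation with a silylimidazole masks the C6 hydroxyl, which would otherwise consume base and open a retro-aldol path in step 8, without enolising the ketone.

Step 8
Reactants: 13 silylated iodoalkenyl ketone
Product: 16 cis-fused bicyclo[5.3.0]dec-2-ene-1,6-diol with C7 tert-butyl ester and C9 silyl ether (C1–OH cis to the ester; C6 epimers), via alkenyllithium 14 (not isolated), via bicyclic trimethylsilyl ether 15 (not isolated)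
Conditions: t-BuLi (2.1 equiv), THF, −78 °C; aq NH4Cl; then citric acid, MeOH, 20 °C
Reagents that add atoms: none
Why: Iodine–lithium exchange on the alkenyl iodide outruns addition of t-BuLi to the hindered ketone, and the alkenyllithium 14 then adds to the C1 ketone within the tether (7-exo-trig), which can only deliver C2 to the face of C1 that carries C6 and therefore gives the cis ring fusion (C1–OH cis to the C7 ester) for either C7 epimer; the tert-butyl ester is too hindered to compete and mild acid methanolysis removes the trimethylsilyl group from 15.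

Step 9
Reactants: 16 bicyclic 1,6-diol
Product: 17 cis-fused 1-hydroxy-6-oxobicyclo[5.3.0]dec-2-ene with C7 tert-butyl ester and C9 silyl ether
Conditions: Dess–Martin periodinane, NaHCO3, CH2Cl2, 0 → 20 °C
Reagents that add atoms: none
Why: Dess–Martin oxidation converts both C6 epimers into one ketone under buffered non-basic conditions that spare the tertiary allylic alcohol and avoid retro-aldol cleavage of the β-hydroxy ketone.

Step 10
Reactants: 17 bicyclic hydroxy ketone
Product: 18 cis-fused bicyclo[5.3.0]dec-2-ene-1,6-diol with C6–OH trans to C1–OH and to the C7 ester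
Conditions: Me4NBH(OAc)3, MeCN/AcOH (1:1), −20 → 0 °C
Reagents that add atoms: none
Why: Hydroxyl-directed (Evans–Saksena) reduction in which the C1 hydroxyl binds the acetoxyborohydride and delivers hydride to the face of the C6 carbonyl that it occupies, so the new C6 hydroxyl is trans to the C1 hydroxyl and to the C7 ester as step 12 requires, while the acidic medium prevents retro-aldol.

Step 11
Reactants: 18 bicyclic trans-1,6-diol
Product: 19 cis-fused bicyclo[5.3.0]dec-2-en-1-ol with C6 mesylate (trans to the ester), C7 tert-butyl ester and C9 silyl ether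
Conditions: MsCl, Et3N, CH2Cl2, −20 °C
Reagents that add atoms: methanesulfonyl chloride, CS(=O)(=O)Cl
Why: Sulfonylation with MsCl and Et3N activates the secondary C6 hydroxyl, the tertiary C1 hydroxyl being unreactive and the amine too weak a base to start the fragmentation.

Step 12
Reactants: 19 bicyclic hydroxy mesylate
Product: 21 tert-butyl (2Z,6E,9R,10S)-9-[(tert-butyldimethylsilyl)oxy]-3-methyl-1-oxo-10-(propan-2-yl)cyclodeca-2,6-diene-7-carboxylate (route numbering; both double bonds cis within the ring), via potassium alkoxide 20 (not isolated)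
Conditions: KN(SiMe3)2 (1.05 equiv), THF, −78 → −20 °C; pH 7 buffer
Reagents that add atoms: none
Why: Deprotonation of the C1 hydroxyl gives alkoxide 20, in which electron push from oxygen forms C1=O while the C1–C7 σ-bond, anti-periplanar to the C6–O bond of the mesylate, becomes the C6=C7 π-bond and mesylate departs (concerted Grob fragmentation), the C7 ester stabilising the developing charge so that even a stepwise retro-aldol then β-elimination ends at the same enoate. The closest known reaction type is the Wharton fragmentation of bicyclic 1,3-diol monosulfonates to medium-ring unsaturated ketones. The ten-membered ring is not closed by bond formation but appears when the bond shared by the five- and seven-membered rings is cut, so no ring-closure mode applies. No stereocentre is created: C1, C6 and C7 become trigonal and C9 and C10 are not involved. The selectivity needed is the ring-cis geometry of C6=C7 (C5 cis to C8), and the substrate secures it because in the cis-fused bicycle with the mesylate trans to the ester the only conformer with C6–OMs anti to C1–C7 places C8 axial on the cycloheptene and gauche to C5, while C2=C3 is already cis within the seven-membered ring. One equivalent of a potassium amide at low temperature leaves no free base to eliminate the C9 silyloxy group from 21 and favours fragmentation over closure to an oxetane.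

Step 13
Reactants: 21 ten-membered silyloxy enone
Product: 22 tert-butyl (2Z,6E,9R,10S)-9-hydroxy-3-methyl-1-oxo-10-(propan-2-yl)cyclodeca-2,6-diene-7-carboxylate (route numbering)
Conditions: HF·pyridine, pyridine, THF, 0 → 20 °C
Reagents that add atoms: none
Why: Fluoride-mediated desilylation under buffered acidic conditions frees the C9 hydroxyl without the base that would eliminate it from the β-hydroxy ketone, and the tert-butyl ester is stable to HF·pyridine.

Step 14
Reactants: 22 ten-membered β-hydroxy enone
Product: 23 tert-butyl (1R,2Z,6E,9R,10S)-1,9-dihydroxy-3-methyl-10-(propan-2-yl)cyclodeca-2,6-diene-7-carboxylate (route numbering)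
Conditions: Me4NBH(OAc)3, MeCN/AcOH (1:1), −30 °C
Reagents that add atoms: none
Why: Evans–Saksena reduction in which the C9-bound acetoxyborohydride delivers hydride intramolecularly to the C1 carbonyl through a chair transition state (1,2-reduction of the enone only), setting C1 (R) 1,3-anti to C9.

Step 15
Reactants: 23 ten-membered 1,9-diol
Product: 24 tert-butyl (1R,2Z,6E,9R,10S)-1,9-bis(acetyloxy)-3-methyl-10-(propan-2-yl)cyclodeca-2,6-diene-7-carboxylate (route numbering)
Conditions: Ac2O, DMAP (cat.), pyridine, CH2Cl2, 20 °C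
Reagents that add atoms: acetic anhydride, CC(=O)OC(C)=O
Why: DMAP-catalysed acylation esterifies both secondary hydroxyls under conditions that leave the alkenes and the tert-butyl ester untouched.

Step 16
Reactants: 24 diacetate tert-butyl ester
Product: 26 (1E,5Z,7R,8S,9R)-7,9-bis(acetyloxy)-5-methyl-8-(propan-2-yl)cyclodeca-1,5-diene-1-carboxylic acid (the target), via trimethylsilyl ester 25 (not isolated)
Conditions: Me3SiOTf, 2,6-lutidine, CH2Cl2, 0 °C; then H2O
Reagents that add atoms: none
Why: Silyl triflate-mediated dealkylation of the tert-butyl ester (loss of 2-methylpropene) gives silyl ester 25, which water hydrolyses to the acid, and the lutidine buffer keeps the medium non-acidic so the acetates and the allylic C1–O bond are spared.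

**Compound list**

1 | 2-(1,3-dioxolan-2-yl)ethylmagnesium bromide (commercial THF solution) | Br[Mg]CCC1OCCO1 | starting material
2 | propyne | CC#C | starting material
3 | [(1Z)-4-(1,3-dioxolan-2-yl)-2-methylbut-1-en-1-yl]copper (Cu cis to the chain) | [Cu]\C=C(C)/CCC1OCCO1 | intermediate (not isolated)
4 | 2-[(3Z)-4-iodo-3-methylbut-3-en-1-yl]-1,3-dioxolane | I\C=C(C)/CCC1OCCO1 | intermediate
5 | (4Z)-5-iodo-4-methylpent-4-enal | I\C=C(C)/CCC=O | intermediate
6 | (S)-4-benzyl-3-(3-methylbutanoyl)oxazolidin-2-one | CC(C)CC(=O)N1[C@@H](Cc2ccccc2)COC1=O | starting material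
7 | tert-butyl 4-oxobutanoate | CC(C)(C)OC(=O)CCC=O | starting material
8 | (Z)-dibutylboron enolate of 6 (O–B cis to the isopropyl group) | CC(C)/C=C(\OB(CCCC)CCCC)N1[C@@H](Cc2ccccc2)COC1=O | intermediate (not isolated)
9 | tert-butyl (4R,5S)-5-[(4S)-4-benzyl-2-oxo-1,3-oxazolidine-3-carbonyl]-4-hydroxy-6-methylheptanoate | CC(C)(C)OC(=O)CC[C@@H](O)[C@@H](C(=O)N1[C@@H](Cc2ccccc2)COC1=O)C(C)C | intermediate
10 | tert-butyl (4R,5S)-5-[(4S)-4-benzyl-2-oxo-1,3-oxazolidine-3-carbonyl]-4-[(tert-butyldimethylsilyl)oxy]-6-methylheptanoate | CC(C)(C)OC(=O)CC[C@@H](O[Si](C)(C)C(C)(C)C)[C@@H](C(=O)N1[C@@H](Cc2ccccc2)COC1=O)C(C)C | intermediate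
11 | tert-butyl (3S,4R)-4-[(tert-butyldimethylsilyl)oxy]-2-oxo-3-(propan-2-yl)cyclopentane-1-carboxylate (C7 epimers and enol) | O=C1C(C(=O)OC(C)(C)C)C[C@@H](O[Si](C)(C)C(C)(C)C)[C@@H]1C(C)C | intermediate
12 | tert-butyl (3S,4R)-4-[(tert-butyldimethylsilyl)oxy]-1-[(4Z)-1-hydroxy-5-iodo-4-methylpent-4-en-1-yl]-2-oxo-3-(propan-2-yl)cyclopentane-1-carboxylate (side chain on C7 cis to the C9 silyloxy group, trans to the C10 isopropyl group; C6 epimers) | O=C1[C@@](C(=O)OC(C)(C)C)(C(O)CC/C(C)=C\I)C[C@@H](O[Si](C)(C)C(C)(C)C)[C@@H]1C(C)C | intermediate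
13 | C6 trimethylsilyl ether of 12 (C6 epimers) | O=C1[C@@](C(=O)OC(C)(C)C)(C(O[Si](C)(C)C)CC/C(C)=C\I)C[C@@H](O[Si](C)(C)C(C)(C)C)[C@@H]1C(C)C | intermediate
14 | (Z)-alkenyllithium from 13 (Li in place of I, cis to C4) | O=C1[C@@](C(=O)OC(C)(C)C)(C(O[Si](C)(C)C)CC/C(C)=C\[Li])C[C@@H](O[Si](C)(C)C(C)(C)C)[C@@H]1C(C)C | intermediate (not isolated)
15 | tert-butyl (9R,10S)-9-[(tert-butyldimethylsilyl)oxy]-1-hydroxy-3-methyl-10-(propan-2-yl)-6-[(trimethylsilyl)oxy]bicyclo[5.3.0]dec-2-ene-7-carboxylate (route numbering; cis-fused, C1–OH cis to the C7 ester; seven-membered ring on the cyclopentane face of the C9 silyloxy group; C6 epimers) | O[C@]12C=C(C)CCC(O[Si](C)(C)C)[C@@]1(C(=O)OC(C)(C)C)C[C@@H](O[Si](C)(C)C(C)(C)C)[C@@H]2C(C)C | intermediate (not isolated)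
16 | tert-butyl (9R,10S)-9-[(tert-butyldimethylsilyl)oxy]-1,6-dihydroxy-3-methyl-10-(propan-2-yl)bicyclo[5.3.0]dec-2-ene-7-carboxylate (route numbering; cis-fused as 15; C6 epimers) | O[C@]12C=C(C)CCC(O)[C@@]1(C(=O)OC(C)(C)C)C[C@@H](O[Si](C)(C)C(C)(C)C)[C@@H]2C(C)C | intermediate
17 | tert-butyl (9R,10S)-9-[(tert-butyldimethylsilyl)oxy]-1-hydroxy-3-methyl-6-oxo-10-(propan-2-yl)bicyclo[5.3.0]dec-2-ene-7-carboxylate (route numbering; cis-fused as 15) | O[C@]12C=C(C)CCC(=O)[C@@]1(C(=O)OC(C)(C)C)C[C@@H](O[Si](C)(C)C(C)(C)C)[C@@H]2C(C)C | intermediate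
18 | tert-butyl (9R,10S)-9-[(tert-butyldimethylsilyl)oxy]-1,6-dihydroxy-3-methyl-10-(propan-2-yl)bicyclo[5.3.0]dec-2-ene-7-carboxylate (route numbering; cis-fused as 15; C6–OH trans to C1–OH and to the C7 ester, cis to C8) | O[C@]12C=C(C)CC[C@@H](O)[C@@]1(C(=O)OC(C)(C)C)C[C@@H](O[Si](C)(C)C(C)(C)C)[C@@H]2C(C)C | intermediate
19 | tert-butyl (9R,10S)-9-[(tert-butyldimethylsilyl)oxy]-1-hydroxy-6-[(methanesulfonyl)oxy]-3-methyl-10-(propan-2-yl)bicyclo[5.3.0]dec-2-ene-7-carboxylate (route numbering; configuration as 18) | O[C@]12C=C(C)CC[C@@H](OS(C)(=O)=O)[C@@]1(C(=O)OC(C)(C)C)C[C@@H](O[Si](C)(C)C(C)(C)C)[C@@H]2C(C)C | intermediate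
20 | potassium C1 alkoxide of 19 | [K+].[O-][C@]12C=C(C)CC[C@@H](OS(C)(=O)=O)[C@@]1(C(=O)OC(C)(C)C)C[C@@H](O[Si](C)(C)C(C)(C)C)[C@@H]2C(C)C | intermediate (not isolated)
21 | tert-butyl (2Z,6E,9R,10S)-9-[(tert-butyldimethylsilyl)oxy]-3-methyl-1-oxo-10-(propan-2-yl)cyclodeca-2,6-diene-7-carboxylate (route numbering; both double bonds cis within the ring) | O=C1/C=C(/C)CC/C=C(/C(=O)OC(C)(C)C)C[C@@H](O[Si](C)(C)C(C)(C)C)[C@@H]1C(C)C | intermediate
22 | tert-butyl (2Z,6E,9R,10S)-9-hydroxy-3-methyl-1-oxo-10-(propan-2-yl)cyclodeca-2,6-diene-7-carboxylate (route numbering) | O=C1/C=C(/C)CC/C=C(/C(=O)OC(C)(C)C)C[C@@H](O)[C@@H]1C(C)C | intermediate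
23 | tert-butyl (1R,2Z,6E,9R,10S)-1,9-dihydroxy-3-methyl-10-(propan-2-yl)cyclodeca-2,6-diene-7-carboxylate (route numbering) | O[C@@H]1/C=C(/C)CC/C=C(/C(=O)OC(C)(C)C)C[C@@H](O)[C@@H]1C(C)C | intermediate
24 | tert-butyl (1R,2Z,6E,9R,10S)-1,9-bis(acetyloxy)-3-methyl-10-(propan-2-yl)cyclodeca-2,6-diene-7-carboxylate (route numbering) | CC(=O)O[C@@H]1/C=C(/C)CC/C=C(/C(=O)OC(C)(C)C)C[C@@H](OC(C)=O)[C@@H]1C(C)C | intermediate
25 | trimethylsilyl (1R,2Z,6E,9R,10S)-1,9-bis(acetyloxy)-3-methyl-10-(propan-2-yl)cyclodeca-2,6-diene-7-carboxylate (route numbering) | CC(=O)O[C@@H]1/C=C(/C)CC/C=C(/C(=O)O[Si](C)(C)C)C[C@@H](OC(C)=O)[C@@H]1C(C)C | intermediate (not isolated)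
26 | (1E,5Z,7R,8S,9R)-7,9-bis(acetyloxy)-5-methyl-8-(propan-2-yl)cyclodeca-1,5-diene-1-carboxylic acid (route numbering 1R,9R,10S) | CC(=O)O[C@@H]1/C=C(/C)CC/C=C(/C(=O)O)C[C@@H](OC(C)=O)[C@@H]1C(C)C | target

**Step count and risks**

Total: 16 steps. Longest linear sequence: 14 steps (steps 3 to 16, from 6 and 7). The aldehyde 5 takes 2 steps (steps 1 and 2) and joins at step 6.

Steps most likely to fail:

Step 8. The alkenyllithium may be lost by proton transfer from C10–H (enolisation of the hindered ketone, then β-elimination of the silyloxy group), or t-BuLi may add to the ketone before the exchange. The fallback makes the C1–C2 bond intermolecularly and closes the ring by metathesis. Setting out again from 11, the magnesium-mediated aldol of step 6 with 4-methylpent-4-enal would give the hydroxy ketone F1, and 1-(trimethylsilyl)imidazole its trimethylsilyl ether F2. Vinylmagnesium bromide with CeCl3 (THF, −78 °C) would then give the C1 vinyl carbinol F3, with addition expected anti to both the C10 isopropyl group and the C7 ester. Ring-closing metathesis of the vinyl and isopropenyl groups with the second-generation Grubbs catalyst (CH2Cl2, 40 °C) closes the trisubstituted cycloheptene and rejoins the route at 15. In this variant the cis fusion rests on the facial selectivity of the addition and no longer on a tether.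

Step 6. The aldol equilibrium may lie on the side of the components, or the adduct may revert during work-up. The fallback activates the nucleophile beforehand. From 11, Me3SiOTf and Et3N (CH2Cl2, 0 °C) give the enol silane F4. Its Mukaiyama aldol addition to 5 promoted by BF3·OEt2 (CH2Cl2, −78 °C) forms the C6–C7 bond irreversibly and rejoins the route at 12.

Step 12. The alkoxide may displace the mesylate intramolecularly (oxetane closure) if the conformer with the anti-periplanar C1–C7 and C6–O bonds is poorly populated. The fallback cuts the same C1–C7 bond one oxidation level higher. From 17, catalytic DBU (CH2Cl2, 0 °C) should trigger retro-aldol ring expansion to the ten-membered β-keto ester F5. NaH followed by PhNTf2 (THF, 0 °C) traps the sodium-chelated enolate as the (Z)-enol triflate F6, with the triflate cis to the ester. Reduction with Pd(OAc)2/PPh3, HCO2H and Bu3N (DMF, 60 °C) replaces the triflate by hydrogen with retention and rejoins the route at 21.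

Further compounds

F1 | step 8 | tert-butyl (3S,4R)-4-[(tert-butyldimethylsilyl)oxy]-1-(1-hydroxy-4-methylpent-4-en-1-yl)-2-oxo-3-(propan-2-yl)cyclopentane-1-carboxylate (side chain on C7 cis to the C9 silyloxy group; C6 epimers) | O=C1[C@@](C(=O)OC(C)(C)C)(C(O)CCC(C)=C)C[C@@H](O[Si](C)(C)C(C)(C)C)[C@@H]1C(C)C
F2 | step 8 | C6 trimethylsilyl ether of F1 | O=C1[C@@](C(=O)OC(C)(C)C)(C(O[Si](C)(C)C)CCC(C)=C)C[C@@H](O[Si](C)(C)C(C)(C)C)[C@@H]1C(C)C
F3 | step 8 | C1 vinyl carbinol from F2 (vinyl cis to the C6 side chain, C1–OH cis to the C7 ester) | C=C[C@@]1(O)[C@@](C(=O)OC(C)(C)C)(C(O[Si](C)(C)C)CCC(C)=C)C[C@@H](O[Si](C)(C)C(C)(C)C)[C@@H]1C(C)C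
F4 | step 6 | tert-butyl (9R,10S)-4-[(tert-butyldimethylsilyl)oxy]-3-(propan-2-yl)-2-[(trimethylsilyl)oxy]cyclopent-1-ene-1-carboxylate (descriptors in route numbering) | C[Si](C)(C)OC1=C(C(=O)OC(C)(C)C)C[C@@H](O[Si](C)(C)C(C)(C)C)[C@@H]1C(C)C
F5 | step 12 | tert-butyl (2Z,9R,10S)-9-[(tert-butyldimethylsilyl)oxy]-3-methyl-1,6-dioxo-10-(propan-2-yl)cyclodec-2-ene-7-carboxylate (route numbering; C7 epimers and enol) | O=C1/C=C(/C)CCC(=O)C(C(=O)OC(C)(C)C)C[C@@H](O[Si](C)(C)C(C)(C)C)[C@@H]1C(C)C
F6 | step 12 | tert-butyl (2Z,6Z,9R,10S)-9-[(tert-butyldimethylsilyl)oxy]-3-methyl-1-oxo-10-(propan-2-yl)-6-[(trifluoromethanesulfonyl)oxy]cyclodeca-2,6-diene-7-carboxylate (route numbering; triflate cis to the ester) | O=C1/C=C(/C)CC/C(OS(=O)(=O)C(F)(F)F)=C(/C(=O)OC(C)(C)C)C[C@@H](O[Si](C)(C)C(C)(C)C)[C@@H]1C(C)C
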